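The runs are simulated on assumed constants, and the scatter is random.

An equilibrium constant is a concentration in disguise, and I needed one before choosing between two charges of coupling partner.

| flask | substrate | coupling partner | remark | time |
|---|---|---|---|---|
| epsilon | 10 mM | 3 equiv | run made earlier |  |
| noon | 15 mM | 3.00 equiv |  | 2.0 d |
| summer | 15 mM | 1.50 equiv |  | 2.0 d |

- epsilon (time / h: tris adduct / %): 1.50: 6.0; 4.00: 22.1; 8.00: 37.2; 12.0: 42.1; 20.0: 46.4; 25.0: 46.0; 30.0: 47.2

(scatter of a reading: 0.5 percentage points)

- which of these holds the largest part of the substrate at the end of noon (bis adduct / single product / tris adduct / substrate)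
- which of these holds the largest part of the substrate at the end of summer (bis adduct / single product / tris adduct / substrate)
- tris adduct at the end of summer, in percent of the substrate charged

I took the last addition, bis adduct plus coupling partner to tris adduct, as reversible. The epsilon run gave tris adduct 47.2% at its last reading. I assumed the rest was bis adduct, so I read the ratio of tris to bis as 0.894 and reckoned free partner at 5.28 mM. Dividing gave 5.91 mM. I called this the half-fill level h, the free partner at which tris adduct equals bis adduct. It is the inverse of the equilibrium constant, and tris over bis is free partner over h.

The noon charge held 15.0 mM of partner beyond two additions per substrate, more than h, so I expected tris adduct to lead there. The summer charge fell 7.50 mM short of two additions, so I expected free partner far below h and tris adduct well under bis adduct. I made no call between single product and bis adduct for summer, since the epsilon run shows readings of tris adduct and not of those two. I chose the noon charge.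

The forecast said tris adduct for noon, single product for summer and 10% tris adduct in summer, adding “any cooperativity could reverse this”. The flasks gave tris adduct in noon, and bis adduct in summer with 8.15% tris adduct.

    substrate + coupling partner → single product (k = 26.0 M⁻¹ h⁻¹)
    coupling partner + single product → bis adduct (k = 40.1 M⁻¹ h⁻¹)
    coupling partner + bis adduct ⇌ tris adduct (K = 220 M⁻¹, k = 14.3 M⁻¹ h⁻¹)
    tris adduct ⇌ isomer of the product (K = 0.180, k = 0.133 h⁻¹)
    2 substrate → self-condensation product (k = 8.69 M⁻¹ h⁻¹)

At 2.00 d in summer, free partner was 0.517 mM, which against h gave a tris-to-bis ratio of 0.0875; the flask showed 0.146, and tris adduct was made at 0.158 of the rate at which it was used up, each step taken net. A neighbour flask, summer with 3.80 equiv of partner, had 18.4 mM free at 2.00 d, which against h gave 3.11, and it held 63.8% tris adduct against 15.7% bis adduct, a ratio of 4.06.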